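I started with the easy step, a straight line through the winter target readings.

| flask | starting material | temperature | remark | time |
|---|---|---|---|---|
| winter | 1 M | 80 °C | run made earlier |  |
| Tuesday's | 2.0 M | 80 °C |  | 10 min |
| Wednesday's | 2.0 M | 110 °C |  | 10 min |
| Friday's | 2.0 M | 95 °C |  | 10 min |
| Sunday's | 2.0 M | 125 °C |  | 10 min |

winter run (percent of the starting material charged)

| time / s | target / % | side product A / % |
|---|---|---|
| 10.0 | 1.2 | 1.0 |
| 15.0 | 2.4 | 0 |
| 25.0 | 5.4 | 0 |
| 40.0 | 6.1 | 0 |
| 50.0 | 7.3 | 0 |
| 60.0 | 8.5 | 0 |

(scatter of a reading: 0.5 percentage points)

- percentages count the starting material that a species holds: one side product B counts as two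
- the earlier runs do not show what temperature does; that part of a forecast is a guess

- which flask leads in share of target in all that became target or side product A or side product B or over-reaction product ("all alike" within 1.5 percentage points) (Tuesday's / Wednesday's / Friday's / Sunday's / all alike)
- share of target in all that became target or side product A or side product B or over-reaction product, Tuesday's
- share of target in all that became target or side product A or side product B or over-reaction product, Wednesday's
- share of target in all that became target or side product A or side product B or over-reaction product, Friday's
- share of target in all that became target or side product A or side product B or over-reaction product, Sunday's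

Between 15.0 s and 60.0 s, target rose from 2.4 % to 8.5 % of the charge. From that I read a filling time 12.3 min, the time a flask would need to turn its whole charge into target at that pace. It is a reading and carries the scatter of 0.5 percentage points. Counted in fractions of the charge, it let me carry the winter pace to Tuesday's, assuming that doubling the charge left the fractional pace alone. The 10 min run is shorter than the filling time, so my reckoning put Tuesday's target near 81.3 % of the charge. For the hotter flasks I had no measured pace, so what temperature does stayed a guess.

The forecast named Tuesday's as the leader in share of target, or selectivity. Its shares, which are a different quantity from my amount of target, were 82 % for Tuesday's, 63 % for Wednesday's, 73 % for Friday's and 50 % for Sunday's, reasoning that “Over-reaction grows as target accumulates”.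

The flasks gave shares of 91.9 % for Tuesday's, 19.9 % for Wednesday's, 68.3 % for Friday's and 0.403 % for Sunday's, so Tuesday's led.

    intermediate C → side product A (k = 6.10 × 10⁻⁴ /s, Ea = 100 kJ/mol)
    starting material + target → side product B (k = 0.00110 /M/s, Ea = 68.0 kJ/mol)
    starting material ⇌ intermediate A (K = 2.00, k = 0.0980 /s, Ea = 86.0 kJ/mol, ΔH = −23.0 kJ/mol)
    intermediate A → intermediate C (k = 0.00160 /s, Ea = 94.0 kJ/mol)
    starting material → target (k = 0.00270 /s, Ea = 98.0 kJ/mol)
    target → over-reaction product (k = 2.00 × 10⁻⁴ /s, Ea = 100 kJ/mol)
    intermediate A → intermediate B (k = 0.0640 /s, Ea = 102 kJ/mol)
    intermediate B → target (k = 0.00170 /s, Ea = 97.0 kJ/mol)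
    (constants at 80 °C)

The largest single effect on the difference in share, Sunday's minus Tuesday's, was what temperature does to the reaction of target to over-reaction product: that difference stands at −92 points, and the run without this effect gives −4.7 points. On Tuesday's, the filling time gave 40.7 % at 5.00 min; target stood at 37.2 %, with intermediate B at 59.0 %. On Sunday's, target fell from 6.74 % at 5.00 min with an e-fold time of 1.77 min, shorter than the filling time, and reached 0.403 % at 10.0 min.

The readings are simulated from invented constants, noise included.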